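**Assumption:** the target has no stereocentres and no stereogenic double bonds (it is achiral and C2-symmetric, with freely rotating indolyl–quinone bonds), so "single enantiomer" needs no stereocontrol. The route below follows the known bromanil/indole approach to bis-indolylquinones; it is a proposal and has not been run here.

## Retrosynthetic overview

1. The target is 2,5-dihydroxy-3,6-di(1H-indol-3-yl)-1,4-benzoquinone; each C–OH is a vinylogous acid and comes from hydrolysis of a vinylogous acyl bromide (C–Br to C–OH, twice).
2. The two quinone–indole C3 bonds come from a double addition–elimination of indole (C3 nucleophile) on tetrabromo-1,4-benzoquinone.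
3. No ring is formed: the quinone ring and both indole rings are purchased intact.
4. Order: both C–C bonds first (step 1), then both C–O bonds (step 2).

## Route

**Step 1**
Reactants: 1, bromanil (2,3,5,6-tetrabromo-1,4-benzoquinone); 2, 1H-indole (2.2 equiv)
Product: 3, 2,5-dibromo-3,6-di(1H-indol-3-yl)-1,4-benzoquinone
Conditions: Cs2CO3 (2.5 equiv), MeCN, 0 °C to rt, dark, N2; chromatography or trituration to remove any 2,6-isomer
Reagents that add atoms: none (all product atoms come from 1 and 2; Cs2CO3 only removes 2 HBr)
Why: Double vinylic substitution (conjugate addition–elimination, SNV) by indole C3 on the tetrahaloquinone. The first indolyl group donates into the carbonyl it is conjugated with, so the second indole adds through the other, more electrophilic carbonyl and lands para to the first (2,5-pattern). No stereocentre is created.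

**Step 2**
Reactants: 3, 2,5-dibromo-3,6-di(1H-indol-3-yl)-1,4-benzoquinone
Product: 4, didemethylasterriquinone D (2,5-dihydroxy-3,6-di(1H-indol-3-yl)-1,4-benzoquinone)
Conditions: 10% aq NaOH, MeOH, reflux, 1–2 h; then 1 M HCl to pH ~2, filter the purple solid
Reagents that add atoms: sodium hydroxide / water, [Na+].[OH-] (O); each OH oxygen comes from hydroxide
Why: Addition–elimination of hydroxide (directly or via the methoxy intermediate) at the two vinylogous acyl bromide carbons gives the resonance-stabilised dihydroxyquinone dianion, which resists further attack. Acidification releases the target; the indole N–H and C3–aryl bonds are inert to aqueous base.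

Checks: 1 (C6Br4O2) + 2 × 2 (C8H7N) gives 3 (C22H12Br2N2O2) + 2 HBr. 3 + 2 HO⁻ gives 4 (C22H14N2O4) + 2 Br⁻. The SMILES of 4 is identical to the target: quinone C1=O, C2–OH, C3–indol-3-yl, C4=O, C5–OH, C6–indol-3-yl, both indoles N–H free.

## Compound list

1 | bromanil (2,3,5,6-tetrabromo-1,4-benzoquinone) | O=C1C(Br)=C(Br)C(=O)C(Br)=C1Br | starting material
2 | 1H-indole | c1ccc2[nH]ccc2c1 | starting material
3 | 2,5-dibromo-3,6-di(1H-indol-3-yl)-1,4-benzoquinone | O=C1C(Br)=C(c2c[nH]c3ccccc23)C(=O)C(Br)=C1c1c[nH]c2ccccc12 | intermediate
4 | didemethylasterriquinone D | O=C1C(O)=C(c2c[nH]c3ccccc23)C(=O)C(O)=C1c1c[nH]c2ccccc12 | target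

## Summary

Total step count: 2
Longest linear sequence: 2

Steps most likely to fail (the route has only two steps, so step 1 is listed twice for its two distinct failure modes):

1. **Step 1, regiochemistry of the second substitution** (2,5- versus 2,6-diindolyl, or over-substitution). Fallback: switch to acid-promoted Michael addition of indole to 2,5-dichloro-1,4-benzoquinone (AcOH or HCl/THF) with DDQ re-oxidation after each addition. Indole can then only add at the two C–H positions, so the pre-placed chlorines fix the 2,5-pattern; the resulting dichloro analogue of 3 is hydrolysed as in step 2.
2. **Step 1, chemoselectivity of the first substitution** (indole N- versus C3-attack, or redox decomposition of indole by the strongly oxidising bromanil). Fallback: make the C–C bonds by Pd-catalysed Stille coupling of N-Boc-3-(tributylstannyl)indole with 2,5-dibromo-3,6-dimethoxy-1,4-benzoquinone (from bromanil and NaOMe/MeOH), then remove Boc and hydrolyse the methyl ethers.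
3. **Step 2, base sensitivity** (incomplete second displacement, or base-induced degradation or ring contraction of the hydroxyquinone). Fallback: displace both bromides with sodium benzyloxide (BnOH/NaH, THF, 0 °C) to give the bis-benzyl ether, then hydrogenolyse (H2, Pd/C) to the hydroquinone and re-oxidise in air to 4, avoiding hot hydroxide.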